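The synthesis rests on opening ring A at the A-C1–A-C6 bond. Ring A carries the depside carbonyl on A-C1, oxygen on A-C2 and A-C4 and pentyl on A-C6. This is the pattern of a linear C12 chain with carbonyls at C1, C3, C5 and C7, and the key step exploits exactly this feature. Its precursor 17 is the ring-B phenol 15, already O-acylated by open-chain 3,5,7-trioxododecanoic acid. Amine base and then dilute acid join chain C2 to C7, expel one water and tautomerise C3 and C5 to the two phenols. Ring A is thus grown on a finished ester bond, and no 2,6-disubstituted benzoic acid ever has to be esterified.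

Key step: step 8

Remark on stereochemistry: 21 has no stereocentre and no hindered axis. It is achiral, so there is no enantiomer to select.
Remark on labels: ring B is numbered B-C1 (carboxyl), B-C2 (heptyl), B-C4 (depside oxygen), B-C6 (methoxy). Chain C1–C12 is the trioxododecanoyl chain of 17, counted from the ester carbonyl.
Remark on the carbon count: chain C1–C4 come from dioxinone 1 and C7–C12 from hexanoyl chloride 5. C5–C6 need a separate acetyl unit, supplied here by acetyl chloride 2. The aromatisation releases a single molecule of water; the other two events are tautomerisations.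

Step 1
Reactants: 1 2,2,6-trimethyl-4H-1,3-dioxin-4-one; 2 acetyl chloride
Product: 4 2,2-dimethyl-6-(2-oxopropyl)-4H-1,3-dioxin-4-one, via lithium dienolate 3 (not isolated)
Conditions: 1 (2.0 equiv), LiHMDS (2.0 equiv), THF, −78 °C; 2 (1.0 equiv), −78 → −20 °C; 1 M HCl
Reagents that add atoms: none
Why: Vinylogous Claisen acylation, in which the cross-conjugated lithium dienolate of the dioxinone takes up acid chlorides at its exocyclic γ-carbon and the second equivalent of dienolate absorbs the acidic proton of the β-keto product, which should hold back double acylation.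

Step 2
Reactants: 5 hexanoyl chloride
Product: 6 N-methoxy-N-methylhexanamide
Conditions: MeNHOMe·HCl (1.1 equiv), K2CO3 (2.2 equiv), CH2Cl2/H2O, 0 °C → rt
Reagents that add atoms: N,O-dimethylhydroxylamine hydrochloride, CNOC.Cl
Why: Schotten–Baumann N-acylation to a Weinreb amide, chosen over the acid chloride for step 3 because its chelated tetrahedral adduct lasts until the quench and so excludes O-acylation, over-addition and proton transfer from product to dianion.

Step 3
Reactants: 4 2,2-dimethyl-6-(2-oxopropyl)-4H-1,3-dioxin-4-one; 6 N-methoxy-N-methylhexanamide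
Product: 8 6-(2,4-dioxononyl)-2,2-dimethyl-4H-1,3-dioxin-4-one, via dilithio dienolate 7 (not isolated)
Conditions: 4 (1.5 equiv), LDA (3.1 equiv, commercial solution), THF, −78 → −40 °C; 6 (1.0 equiv), −78 → −40 °C; cold 1 M HCl
Reagents that add atoms: none
Why: Dianion Claisen acylation, in which the first deprotonation takes the doubly activated ring-side methylene and the second the terminal methyl, so the last-formed and most reactive terminal carbanion attacks the Weinreb amide and extends the chain by the hexanoyl unit.

Step 4
Reactants: 9 2-methoxy-6-methylbenzoic acid; 10 1-bromohexane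
Product: 12 2-heptyl-6-methoxybenzoic acid, via benzylic dilithio dianion 11 (not isolated)
Conditions: LDA (2.2 equiv, commercial solution), THF, −78 → 0 °C; 10 (1.2 equiv), −78 °C → rt; 1 M HCl
Reagents that add atoms: none
Why: Lateral (benzylic) lithiation of an ortho-toluic acid as its carboxylate dianion followed by SN2 alkylation, where the neighbouring carboxylate stabilises the benzylic anion, cannot self-condense as an ester would, and methyl plus hexyl gives the heptyl chain.

Step 5
Reactants: 12 2-heptyl-6-methoxybenzoic acid
Product: 13 tert-butyl 2-heptyl-6-methoxybenzoate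
Conditions: Cl3CC(=NH)OtBu (2 equiv), BF3·OEt2 (cat.), CH2Cl2/cyclohexane, rt
Reagents that add atoms: tert-butyl 2,2,2-trichloroacetimidate, CC(C)(C)OC(=N)C(Cl)(Cl)Cl
Why: Acid-catalysed trichloroacetimidate O-tert-butylation forms the new bond at the carboxyl oxygen through a tert-butyl cation, so the two ortho substituents that shield the carbonyl carbon do not slow it.

Step 6
Reactants: 13 tert-butyl 2-heptyl-6-methoxybenzoate
Product: 15 tert-butyl 2-heptyl-4-hydroxy-6-methoxybenzoate, via aryl pinacol boronate 14 (not isolated)
Conditions: [Ir(OMe)(cod)]2 (1.5 mol %), dtbpy (3 mol %), B2pin2 (0.6 equiv), THF, 80 °C; then 30 % aq H2O2, aq NaOH (1 equiv), THF, 0 °C → rt; 1 M HCl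
Reagents that add atoms: bis(pinacolato)diboron, CC1(C)OB(OC1(C)C)B1OC(C)(C)C(C)(C)O1 (boryl group of 14); hydrogen peroxide, OO (phenol oxygen of 15)
Why: Sterically governed iridium-catalysed aromatic C–H borylation and one-pot peroxide oxidation of the C–B bond, directed to B-C4 because it is the only ring hydrogen without an ortho substituent (B-C3–H adjoins heptyl, B-C5–H adjoins methoxy), while the hindered tert-butyl ester should resist cold basic peroxide.

Step 7
Reactants: 8 6-(2,4-dioxononyl)-2,2-dimethyl-4H-1,3-dioxin-4-one; 15 tert-butyl 2-heptyl-4-hydroxy-6-methoxybenzoate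
Product: 17 tert-butyl 2-heptyl-6-methoxy-4-[(3,5,7-trioxododecanoyl)oxy]benzoate (keto–enol mixture, drawn all-keto), via acylketene 16 (not isolated)
Conditions: 15 (1.5 equiv, 0.5 M), toluene, 110 °C, slow addition of 8 (1.0 equiv), N2 sweep; concentrate, use crude together with surplus 15
Reagents that add atoms: none
Why: Thermal retro-hetero-Diels–Alder fragmentation of the dioxinone releases acetone and acylketene 16, which adds the phenol O–H (acylketene trapping, established for phenols as well as alcohols); keeping 15 concentrated and in excess while 8 is fed in slowly should let this bimolecular capture outrun closure of the ketene onto its own C5 enol oxygen, and the neutral medium leaves the tert-butyl ester and methyl ether untouched.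

Step 8
Reactants: 17 tert-butyl 2-heptyl-6-methoxy-4-[(3,5,7-trioxododecanoyl)oxy]benzoate
Product: 19 tert-butyl 4-[(2,4-dihydroxy-6-pentylbenzoyl)oxy]-2-heptyl-6-methoxybenzoate, via aldol adduct 18 (not isolated)
Conditions: Et3N (2 equiv), CH2Cl2 (0.05 M), 0 °C → rt; then 1 M aq HCl, two-phase, rt; surplus 15 recovered on chromatography
Reagents that add atoms: none
Why: Triethylamine takes 17 only to a mono-enolate, so the C7 ketone remains a free electrophile and chain C2, acidified by the aryl ester and the C3 ketone, adds to it to give aldol 18, forming the A-C1–A-C6 bond. Dilute aqueous acid, too weak to touch the tert-butyl ester and free of any alcohol that could transesterify, then removes the tertiary C7 hydroxyl as one molecule of water, and the C3 and C5 carbonyls tautomerise to the A-C2 and A-C4 phenols, which makes the sequence irreversible. The closest known reaction type is the biomimetic aldol aromatisation of 3,5,7-triketo esters released from diketo-dioxinones. Ring A closes in the 6-(enolendo)-exo-trig mode, and the two transient stereocentres of 18 are erased on aromatisation, so 19 contains none and no control element is needed. The selectivity required is between cyclisation modes, because C6-to-C1 Claisen closure, attack of the C5 enol oxygen on C1 (pyranone) and E1cB release of the acylketene would each expel the phenoxide of 15. These paths are restrained by the weak base (no polyanion that silences the ketones), by the cold aprotic non-nucleophilic medium, by the surplus 15 that can recapture any released ketene, and by the substrate itself, in which a ketone outranks an ester as acceptor and the ring-B tert-butyl ester, twisted out of conjugation by heptyl and methoxy, keeps the phenoxide a modest leaving group.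

Step 9
Reactants: 19 tert-butyl 4-[(2,4-dihydroxy-6-pentylbenzoyl)oxy]-2-heptyl-6-methoxybenzoate
Product: 20 tert-butyl 2-heptyl-4-[(2-hydroxy-4-methoxy-6-pentylbenzoyl)oxy]-6-methoxybenzoate
Conditions: MeI (1.1 equiv), K2CO3 (1.05 equiv), acetone, rt
Reagents that add atoms: methyl iodide, CI
Why: Regioselective Williamson etherification, in which the A-C4 hydroxyl para to the ester is the more acidic and accessible phenol, the A-C2 hydroxyl is tied up in a hydrogen bond to the depside carbonyl, and the para-phenoxide deactivates that carbonyl towards cleavage.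

Step 10
Reactants: 20 tert-butyl 2-heptyl-4-[(2-hydroxy-4-methoxy-6-pentylbenzoyl)oxy]-6-methoxybenzoate
Product: 21 2-heptyl-4-[(2-hydroxy-4-methoxy-6-pentylbenzoyl)oxy]-6-methoxybenzoic acid (CNP0518349.0)
Conditions: TFA/CH2Cl2 (1:4), Et3SiH (2.5 equiv), 0 °C → rt, short contact time
Reagents that add atoms: none
Why: Acidolysis of the tert-butyl ester by alkyl–oxygen (AAL1) cleavage, with triethylsilane reducing the tert-butyl cation before it can alkylate electron-rich ring A, under conditions that aryl esters, aryl methyl ethers and the chelated phenol tolerate.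

Compound list
1 | 2,2,6-trimethyl-4H-1,3-dioxin-4-one | CC1=CC(=O)OC(C)(C)O1 | starting material
2 | acetyl chloride | CC(=O)Cl | starting material
3 | lithium dienolate of 1 (lithium 2,2-dimethyl-6-methylidene-1,3-dioxin-4-olate) | C=C1C=C([O-])OC(C)(C)O1.[Li+] | intermediate
4 | 2,2-dimethyl-6-(2-oxopropyl)-4H-1,3-dioxin-4-one | CC(=O)CC1=CC(=O)OC(C)(C)O1 | intermediate
5 | hexanoyl chloride | CCCCCC(=O)Cl | starting material
6 | N-methoxy-N-methylhexanamide | CCCCCC(=O)N(C)OC | intermediate
7 | dilithio dienolate (dianion) of 4 | C=C([O-])C=C1C=C([O-])OC(C)(C)O1.[Li+].[Li+] | intermediate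
8 | 6-(2,4-dioxononyl)-2,2-dimethyl-4H-1,3-dioxin-4-one | CCCCCC(=O)CC(=O)CC1=CC(=O)OC(C)(C)O1 | intermediate
9 | 2-methoxy-6-methylbenzoic acid | Cc1cccc(OC)c1C(=O)O | starting material
10 | 1-bromohexane | CCCCCCBr | starting material
11 | benzylic dilithio dianion of 9 | [CH2-]c1cccc(OC)c1C(=O)[O-].[Li+].[Li+] | intermediate
12 | 2-heptyl-6-methoxybenzoic acid | CCCCCCCc1cccc(OC)c1C(=O)O | intermediate
13 | tert-butyl 2-heptyl-6-methoxybenzoate | CCCCCCCc1cccc(OC)c1C(=O)OC(C)(C)C | intermediate
14 | tert-butyl 2-heptyl-6-methoxy-4-(4,4,5,5-tetramethyl-1,3,2-dioxaborolan-2-yl)benzoate | CCCCCCCc1cc(B2OC(C)(C)C(C)(C)O2)cc(OC)c1C(=O)OC(C)(C)C | intermediate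
15 | tert-butyl 2-heptyl-4-hydroxy-6-methoxybenzoate | CCCCCCCc1cc(O)cc(OC)c1C(=O)OC(C)(C)C | intermediate
16 | 3,5,7-trioxododec-1-en-1-one (acylketene) | CCCCCC(=O)CC(=O)CC(=O)C=C=O | intermediate
17 | tert-butyl 2-heptyl-6-methoxy-4-[(3,5,7-trioxododecanoyl)oxy]benzoate | CCCCCC(=O)CC(=O)CC(=O)CC(=O)Oc1cc(CCCCCCC)c(C(=O)OC(C)(C)C)c(OC)c1 | intermediate
18 | tert-butyl 2-heptyl-4-{[(2-hydroxy-4,6-dioxo-2-pentylcyclohexyl)carbonyl]oxy}-6-methoxybenzoate (stereoisomer mixture, transient) | CCCCCC1(O)CC(=O)CC(=O)C1C(=O)Oc2cc(CCCCCCC)c(C(=O)OC(C)(C)C)c(OC)c2 | intermediate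
19 | tert-butyl 4-[(2,4-dihydroxy-6-pentylbenzoyl)oxy]-2-heptyl-6-methoxybenzoate | CCCCCCCc1cc(OC(=O)c2c(O)cc(O)cc2CCCCC)cc(OC)c1C(=O)OC(C)(C)C | intermediate
20 | tert-butyl 2-heptyl-4-[(2-hydroxy-4-methoxy-6-pentylbenzoyl)oxy]-6-methoxybenzoate | CCCCCCCc1cc(OC(=O)c2c(O)cc(OC)cc2CCCCC)cc(OC)c1C(=O)OC(C)(C)C | intermediate
21 | 2-heptyl-4-[(2-hydroxy-4-methoxy-6-pentylbenzoyl)oxy]-6-methoxybenzoic acid | CCCCCCCc1cc(OC(=O)c2c(O)cc(OC)cc2CCCCC)cc(OC)c1C(=O)O | target

Total step count: 10.
Longest linear sequence: 7 steps (9 → 12 → 13 → 15 → 17 → 19 → 20 → 21, that is steps 4, 5, 6, 7, 8, 9, 10).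

Steps most likely to fail

Step 8. Loss of the ring-B phenoxide may overtake the C2-to-C7 aldol, through Claisen closure, lactonisation by the C5 enol oxygen or E1cB fragmentation of the activated aryl ester. The fallback builds ring A on a robust alkyl ester and makes the depside bond afterwards by classical esterification. It sets out from 8 and returns at 20.
- 8 is heated in toluene with benzyl alcohol, again through 16, to give benzyl 3,5,7-trioxododecanoate F1.
- The usual base-then-acid aromatisation is safe here, because an alkoxide is a poor leaving group. It should give benzyl 2,4-dihydroxy-6-pentylbenzoate F2.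
- Methyl iodide and potassium carbonate convert this into benzyl 2-hydroxy-4-methoxy-6-pentylbenzoate F3.
- Hydrogenolysis over palladium on carbon frees 2-hydroxy-4-methoxy-6-pentylbenzoic acid F4.
- Carbodiimide coupling of this acid with phenol 15 (DCC, catalytic DMAP, toluene) delivers 20.

Step 7. The acylketene may be consumed by its own C5 enol oxygen or by dimerisation before the weakly nucleophilic phenol adds, and the adduct may revert at 110 °C. The fallback replaces the thermal open-chain ketene by a photochemically generated aromatic one at room temperature. It sets out from 8 and 15 and returns at 20.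
- Triethylamine in dichloromethane aromatises 8 with the acetonide intact, giving 7-hydroxy-2,2-dimethyl-5-pentyl-4H-1,3-benzodioxin-4-one F5.
- Methyl iodide and potassium carbonate give 7-methoxy-2,2-dimethyl-5-pentyl-4H-1,3-benzodioxin-4-one F6.
- Irradiation at about 300 nm in dichloromethane with 15 expels acetone and passes through the quinoketene 3-methoxy-6-(oxomethylidene)-5-pentylcyclohexa-2,4-dien-1-one F7. This adds the phenol O–H and gives 20 directly, with the A-C2 hydroxyl free.

Step 3. Several things may erode the dianion acylation: incomplete second deprotonation, proton exchange between dianion and amide, attack through the internal carbon, or premature base-induced cyclisation of the product. The fallback avoids dianions by using chelation-controlled C-acylation followed by decarboxylation. It sets out from 1 and 5 and returns at 8.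
- Dienolate 3 is acylated with the acid chloride of monoallyl malonate to give allyl 4-(2,2-dimethyl-4-oxo-4H-1,3-dioxin-6-yl)-3-oxobutanoate F8.
- Magnesium chloride and pyridine direct hexanoyl chloride 5 to the methylene between ester and ketone, giving allyl 2-[(2,2-dimethyl-4-oxo-4H-1,3-dioxin-6-yl)acetyl]-3-oxooctanoate F9.
- Catalytic Pd(PPh3)4 with morpholine removes the allyl group, and the resulting acid loses carbon dioxide to give 8.

Further compounds
F1 | step 8 | benzyl 3,5,7-trioxododecanoate | CCCCCC(=O)CC(=O)CC(=O)CC(=O)OCc1ccccc1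
F2 | step 8 | benzyl 2,4-dihydroxy-6-pentylbenzoate | CCCCCc1cc(O)cc(O)c1C(=O)OCc1ccccc1
F3 | step 8 | benzyl 2-hydroxy-4-methoxy-6-pentylbenzoate | CCCCCc1cc(OC)cc(O)c1C(=O)OCc1ccccc1
F4 | step 8 | 2-hydroxy-4-methoxy-6-pentylbenzoic acid | CCCCCc1cc(OC)cc(O)c1C(=O)O
F5 | step 7 | 7-hydroxy-2,2-dimethyl-5-pentyl-4H-1,3-benzodioxin-4-one | CCCCCc1cc(O)cc2OC(C)(C)OC(=O)c12
F6 | step 7 | 7-methoxy-2,2-dimethyl-5-pentyl-4H-1,3-benzodioxin-4-one | CCCCCc1cc(OC)cc2OC(C)(C)OC(=O)c12
F7 | step 7 | 3-methoxy-6-(oxomethylidene)-5-pentylcyclohexa-2,4-dien-1-one | CCCCCC1=CC(OC)=CC(=O)C1=C=O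
F8 | step 3 | allyl 4-(2,2-dimethyl-4-oxo-4H-1,3-dioxin-6-yl)-3-oxobutanoate | C=CCOC(=O)CC(=O)CC1=CC(=O)OC(C)(C)O1
F9 | step 3 | allyl 2-[(2,2-dimethyl-4-oxo-4H-1,3-dioxin-6-yl)acetyl]-3-oxooctanoate | CCCCCC(=O)C(C(=O)OCC=C)C(=O)CC1=CC(=O)OC(C)(C)O1
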